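**Retrosynthetic overview**

1. The three ester C–O bonds are made last: the cyclobutane triacid (phenol masked as its pivalate) is joined to three molecules of the C6-epimeric amino alcohol by Mitsunobu esterification with inversion at C6.
2. The strategy rests on the cyclobutane bond between C1 (the benzylic CH carrying the 4-hydroxy-3-methoxyphenyl ring) and C4 (the quaternary carbon carrying CH3 and CO2R). Both carbons stabilise a radical, so this bond is formed by loss of N2 from a pyrrolidine whose nitrogen bridges C1 and C4.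
3. The pyrrolidine ring comes from a silver-catalysed [3+2] cycloaddition of the vanillin/alanine azomethine ylide with the E-acrylate end of a diene diester. Its benzylic C5 is then epimerised to the all-trans isomer.
4. The amino alcohol comes from an intramolecular Pauson–Khand reaction of an N-tethered 1,7-enyne, which forms the cyclopentenone and piperidine rings together. The enyne stereocentre comes from a copper-catalysed allylic methylation.
5. Ring order: pyrrolidine (step 5), then cyclobutane by ring contraction (step 7); the bicyclic amine (step 12) is made separately; the coupling forms no ring.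

Key step: step 7

Remark: the phenol is carried as its pivalate, because ammonia released from ammonium carbamate at 80 °C would cleave an aryl acetate and the free guaiacol would be oxidised by the iodane.
Remark: the amino alcohol units are taken as drawn, (4R,4aR,6R,7R,7aS); the coupling partner is the 6S epimer because the Mitsunobu reaction inverts C6.
Remark: tert-butyl but-2-ynoate, but-2-yn-1-amine hydrochloride, QUINAP and TaniaPhos are assumed to be purchasable.

**Route**

Step 1
Reactants: 1 but-3-enylmagnesium bromide; 2 tert-butyl but-2-ynoate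
Product: 4 tert-butyl (2E)-3-methylhepta-2,6-dienoate, via but-3-enylcopper 3 (not isolated)
Conditions: CuBr·SMe2 (1.2 equiv), THF, −40 to −78 °C; MeOH quench at −78 °C
Reagents that add atoms: none
Why: Syn-carbocupration of the ynoate and protonation of the vinylcopper at low temperature with retention place the butenyl chain trans to the ester, which fixes the 2E geometry.

Step 2
Reactants: 4 tert-butyl (2E)-3-methylhepta-2,6-dienoate; 5 tert-butyl acrylate
Product: 6 di-tert-butyl (2E,6E)-3-methylocta-2,6-dienedioate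
Conditions: second-generation Hoveyda–Grubbs catalyst (2 mol%), 5 (3 equiv), CH2Cl2, 40 °C
Reagents that add atoms: none
Why: Olefin cross-metathesis of a terminal alkene with an acrylate gives the E-enoate, and the trisubstituted enoate is too hindered and electron-poor to take part.

Step 3
Reactants: 7 vanillin
Product: 8 4-formyl-2-methoxyphenyl pivalate
Conditions: t-BuCOCl, Et3N, DMAP (cat.), CH2Cl2, 0 °C
Reagents that add atoms: pivaloyl chloride, CC(C)(C)C(=O)Cl
Why: O-acylation of the phenol gives a hindered aryl ester that deactivates the ring toward the iodane and should resist amines and ammonia in the later steps.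

Step 4
Reactants: 8 4-formyl-2-methoxyphenyl pivalate; 9 L-alanine tert-butyl ester hydrochloride
Product: 10 tert-butyl (2S)-2-{[(E)-(3-methoxy-4-pivaloyloxyphenyl)methylidene]amino}propanoate
Conditions: Et3N, MgSO4, CH2Cl2, rt
Reagents that add atoms: none
Why: Imine condensation of the aldehyde with the primary amine; the alanine stereocentre is lost on metalation in step 5 and does not matter.

Step 5
Reactants: 10 tert-butyl (2S)-2-{[(E)-(3-methoxy-4-pivaloyloxyphenyl)methylidene]amino}propanoate; 6 di-tert-butyl (2E,6E)-3-methylocta-2,6-dienedioate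
Product: 11 di-tert-butyl (2S,3S,4S,5R)-5-[3-methoxy-4-(pivaloyloxy)phenyl]-2-methyl-3-[(3E)-5-tert-butoxy-3-methyl-5-oxopent-3-en-1-yl]pyrrolidine-2,4-dicarboxylate
Conditions: AgOAc (5 mol%), QUINAP (5.5 mol%, as whichever enantiomer delivers 11), i-Pr2NEt (10 mol%), THF, −20 °C to rt
Reagents that add atoms: none
Why: Catalytic asymmetric 1,3-dipolar cycloaddition of the N,O-chelated W-shaped silver azomethine ylide at the disubstituted acrylate alkene only: the ylide geometry puts the aryl cis to the C2 ester, endo approach puts the C4 ester cis to both, the E-alkene puts the side chain trans to the C4 ester and cis to the C2 methyl, and the QUINAP enantiomer (chosen by trial) selects the ylide face.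

Step 6
Reactants: 11 di-tert-butyl (2S,3S,4S,5R)-5-[3-methoxy-4-(pivaloyloxy)phenyl]-2-methyl-3-[(3E)-5-tert-butoxy-3-methyl-5-oxopent-3-en-1-yl]pyrrolidine-2,4-dicarboxylate
Product: 12 di-tert-butyl (2S,3S,4S,5S)-5-[3-methoxy-4-(pivaloyloxy)phenyl]-2-methyl-3-[(3E)-5-tert-butoxy-3-methyl-5-oxopent-3-en-1-yl]pyrrolidine-2,4-dicarboxylate
Conditions: [Cp*IrI2]2 (2.5 mol%), toluene, 100 °C, argon; unchanged 11 recycled
Reagents that add atoms: none
Why: Reversible dehydrogenation–rehydrogenation of the benzylic secondary amine by the trivalent iridium catalyst (amine racemisation by hydrogen borrowing) passes through the 2-aryl-1-pyrroline, so C5 (and C4 through the imine–enamine tautomer) equilibrate while quaternary C2 and C3 cannot, and the mixture should settle on the all-trans isomer in which the aryl no longer stands cis to the C4 ester; no alkoxide or thiyl radical is present that would scramble the E-enoate.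

Step 7
Reactants: 12 di-tert-butyl (2S,3S,4S,5S)-5-[3-methoxy-4-(pivaloyloxy)phenyl]-2-methyl-3-[(3E)-5-tert-butoxy-3-methyl-5-oxopent-3-en-1-yl]pyrrolidine-2,4-dicarboxylate
Product: 15 di-tert-butyl (1R,2S,3S,4S)-2-[(3E)-5-tert-butoxy-3-methyl-5-oxopent-3-en-1-yl]-4-[3-methoxy-4-(pivaloyloxy)phenyl]-1-methylcyclobutane-1,3-dicarboxylate, via 1,1-diazene 13 (not isolated), via 1,4-biradical 14 (not isolated)
Conditions: PhI(OH)OTs (2.5 equiv), NH2CO2NH4 (8 equiv), CF3CH2OH, 80 °C
Reagents that add atoms: none
Why: PhI(OH)OTs and ammonia from ammonium carbamate form the iodonitrene PhI=NH, which aminates the ring nitrogen, and a second equivalent of the iodane oxidises the hydrazine to the 1,1-diazene 13, which loses N2 to the singlet 1,4-biradical 14 with its radical centres at the benzylic carbon and at the methyl- and ester-bearing tertiary carbon. The closest known reaction is the iodonitrene-mediated contraction of polysubstituted 2-arylpyrrolidine esters to cyclobutanes, a variant of 1,1-diazene extrusion from N-aminopyrrolidines. The four-membered ring closes by radical–radical recombination of the 1,4-biradical, joining the former C5 and C2 of the pyrrolidine. The two stereocentres at the new bond are carried over with retention from C5 and C2 of 12, because collapse of the singlet biradical is expected to be faster than rotation about its C–C bonds, while the former C3 and C4 are untouched. The step needs ring closure to outrun β-scission of the central C–C bond into two alkenes and needs the oxidant to spare the arene, the enoate and the esters. Both radical termini are stabilised and held close in the all-trans array, the arene is deactivated as its pivalate, the alkene is an electron-poor enoate, and the excess ammonium carbamate buffers the TsOH so that the tert-butyl esters survive.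

Step 8
Reactants: 15 di-tert-butyl (1R,2S,3S,4S)-2-[(3E)-5-tert-butoxy-3-methyl-5-oxopent-3-en-1-yl]-4-[3-methoxy-4-(pivaloyloxy)phenyl]-1-methylcyclobutane-1,3-dicarboxylate
Product: 16 (1R,2S,3S,4S)-2-[(3E)-4-carboxy-3-methylbut-3-en-1-yl]-4-[3-methoxy-4-(pivaloyloxy)phenyl]-1-methylcyclobutane-1,3-dicarboxylic acid
Conditions: CF3CO2H/CH2Cl2 (1:3), 0 °C to rt
Reagents that add atoms: none
Why: Acidolysis of the three tert-butyl esters through the tert-butyl cation leaves the aryl pivalate, the enoate geometry and the non-enolising stereocentres untouched.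

Step 9
Reactants: 17 but-2-yn-1-amine hydrochloride
Product: 18 tert-butyl but-2-yn-1-ylcarbamate
Conditions: Boc2O, Et3N, CH2Cl2, 0 °C to rt
Reagents that add atoms: di-tert-butyl dicarbonate, CC(C)(C)OC(=O)OC(=O)OC(C)(C)C
Why: Carbamate formation gives an N–H acidic enough for alkylation and a group that tolerates cobalt carbonyl and is later reduced to N-methyl.

Step 10
Reactants: 18 tert-butyl but-2-yn-1-ylcarbamate; 19 (E)-1,4-dibromobut-2-ene
Product: 20 tert-butyl [(2E)-4-bromobut-2-en-1-yl](but-2-yn-1-yl)carbamate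
Conditions: NaH, DMF, 0 °C; 19 (3 equiv)
Reagents that add atoms: none
Why: N-alkylation of the carbamate anion by SN2 at one allylic bromide, with the excess dibromide suppressing double alkylation.

Step 11
Reactants: 20 tert-butyl [(2E)-4-bromobut-2-en-1-yl](but-2-yn-1-yl)carbamate
Product: 21 tert-butyl (but-2-yn-1-yl)[(2R)-2-methylbut-3-en-1-yl]carbamate
Conditions: MeMgBr (1.2 equiv), CuBr·SMe2 (5 mol%), TaniaPhos (6 mol%), CH2Cl2, −75 °C
Reagents that add atoms: methylmagnesium bromide, C[Mg]Br
Why: Copper-catalysed asymmetric allylic alkylation of the E-allylic bromide in the SN2′ sense gives the branched product, the ligand antipode being chosen to deliver the R centre that becomes C4 of the piperidine.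

Step 12
Reactants: 21 tert-butyl (but-2-yn-1-yl)[(2R)-2-methylbut-3-en-1-yl]carbamate
Product: 23 tert-butyl (4R,4aR)-4,7-dimethyl-6-oxo-1,3,4,4a,5,6-hexahydro-2H-cyclopenta[c]pyridine-2-carboxylate, via dicobalt hexacarbonyl alkyne complex 22 (not isolated)
Conditions: Co2(CO)8 (1.1 equiv), CH2Cl2, rt; then N-methylmorpholine N-oxide (8 equiv), 0 °C to rt
Reagents that add atoms: octacarbonyldicobalt, O=C=[Co](=C=O)(=C=O)(=C=O)[Co](=C=O)(=C=O)(=C=O)=C=O
Why: Intramolecular Pauson–Khand reaction of the 1,7-enyne forms both rings, the alkyne methyl ending α to the ketone, and a chair-like tether with the allylic methyl equatorial sets C4a so that the 4-methyl is trans to C5 (cis to H-4a).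

Step 13
Reactants: 23 tert-butyl (4R,4aR)-4,7-dimethyl-6-oxo-1,3,4,4a,5,6-hexahydro-2H-cyclopenta[c]pyridine-2-carboxylate
Product: 25 tert-butyl (4R,4aR,7R,7aS)-4,7-dimethyl-6-oxooctahydro-2H-cyclopenta[c]pyridine-2-carboxylate, via 7-epi ketone 24 (not isolated)
Conditions: H2 (4 atm), Pd/C, EtOAc; filter; NaOMe (cat.), MeOH, rt
Reagents that add atoms: none
Why: Syn hydrogenation of the enone from the face of H-4a (opposite the piperidine carbons) sets the cis ring fusion, and base equilibration of the α-stereocentre then moves the 7-methyl trans to C1, the more stable arrangement.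

Step 14
Reactants: 25 tert-butyl (4R,4aR,7R,7aS)-4,7-dimethyl-6-oxooctahydro-2H-cyclopenta[c]pyridine-2-carboxylate
Product: 26 tert-butyl (4R,4aR,6S,7R,7aS)-6-hydroxy-4,7-dimethyloctahydro-2H-cyclopenta[c]pyridine-2-carboxylate
Conditions: LiBH(s-Bu)3 (L-Selectride), THF, −78 °C; H2O
Reagents that add atoms: none
Why: The bulky hydride should attack the cyclopentanone from the face opposite the adjacent 7-methyl, as in reductions of 2-alkylcyclopentanones, giving the alcohol cis to that methyl (6S).

Step 15
Reactants: 26 tert-butyl (4R,4aR,6S,7R,7aS)-6-hydroxy-4,7-dimethyloctahydro-2H-cyclopenta[c]pyridine-2-carboxylate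
Product: 27 (4R,4aR,6S,7R,7aS)-2,4,7-trimethyloctahydro-1H-cyclopenta[c]pyridin-6-ol
Conditions: LiAlH4, THF, reflux; Na2SO4·10H2O work-up
Reagents that add atoms: none
Why: Hydride reduction of the tert-butyl carbamate converts its carbonyl carbon into the N-methyl group without touching a stereocentre.

Step 16
Reactants: 16 (1R,2S,3S,4S)-2-[(3E)-4-carboxy-3-methylbut-3-en-1-yl]-4-[3-methoxy-4-(pivaloyloxy)phenyl]-1-methylcyclobutane-1,3-dicarboxylic acid; 27 (4R,4aR,6S,7R,7aS)-2,4,7-trimethyloctahydro-1H-cyclopenta[c]pyridin-6-ol (one of the three molecules that are incorporated)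
Product: 28 O-pivaloyl derivative of the target (the triester with the phenol still protected)
Conditions: PPh3 (5 equiv), DIAD (5 equiv), 27 (3.6 equiv in all), THF, 0 °C to rt
Reagents that add atoms: second molecule of amino alcohol 27, O[C@H]1C[C@H]2[C@H](CN(C)C[C@@H]2C)[C@H]1C; third molecule of amino alcohol 27, O[C@H]1C[C@H]2[C@H](CN(C)C[C@@H]2C)[C@H]1C
Why: Threefold Mitsunobu esterification that consumes one molecule of 27 per carboxyl group, each carboxylate displacing the alkoxyphosphonium group by SN2 with inversion at C6 (6S to 6R); the hindered α-quaternary acid acts only as a nucleophile and the phenol is masked.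

Step 17
Reactants: 28 O-pivaloyl derivative of the target
Product: 29 CNP0251577.2
Conditions: K2CO3 (1.5 equiv), MeOH, 0 °C to rt
Reagents that add atoms: none
Why: Methanolysis of the aryl ester with its phenoxide leaving group should be much faster than transesterification of the three hindered secondary alkyl esters, and the conditions are too mild to epimerise C–H centres or move the enoate.

**Compound list**

1 | but-3-enylmagnesium bromide | C=CCC[Mg]Br | starting material
2 | tert-butyl but-2-ynoate | CC#CC(=O)OC(C)(C)C | starting material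
3 | but-3-enylcopper | C=CCC[Cu] | intermediate
4 | tert-butyl (2E)-3-methylhepta-2,6-dienoate | CC(C)(C)OC(=O)/C=C(\C)CCC=C | intermediate
5 | tert-butyl acrylate | C=CC(=O)OC(C)(C)C | starting material
6 | di-tert-butyl (2E,6E)-3-methylocta-2,6-dienedioate | CC(C)(C)OC(=O)/C=C(\C)CC/C=C/C(=O)OC(C)(C)C | intermediate
7 | vanillin | COc1cc(C=O)ccc1O | starting material
8 | 4-formyl-2-methoxyphenyl pivalate | COc1cc(C=O)ccc1OC(=O)C(C)(C)C | intermediate
9 | L-alanine tert-butyl ester hydrochloride | C[C@H](N)C(=O)OC(C)(C)C.Cl | starting material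
10 | tert-butyl (2S)-2-{[(E)-(3-methoxy-4-pivaloyloxyphenyl)methylidene]amino}propanoate | COc1cc(/C=N/[C@@H](C)C(=O)OC(C)(C)C)ccc1OC(=O)C(C)(C)C | intermediate
11 | di-tert-butyl (2S,3S,4S,5R)-5-[3-methoxy-4-(pivaloyloxy)phenyl]-2-methyl-3-[(3E)-5-tert-butoxy-3-methyl-5-oxopent-3-en-1-yl]pyrrolidine-2,4-dicarboxylate (aryl, C4 ester and C2 ester mutually cis) | COc1cc([C@H]2[C@@H](C(=O)OC(C)(C)C)[C@H](CC/C(C)=C/C(=O)OC(C)(C)C)[C@@](N2)(C)C(=O)OC(C)(C)C)ccc1OC(=O)C(C)(C)C | intermediate
12 | di-tert-butyl (2S,3S,4S,5S)-5-[3-methoxy-4-(pivaloyloxy)phenyl]-2-methyl-3-[(3E)-5-tert-butoxy-3-methyl-5-oxopent-3-en-1-yl]pyrrolidine-2,4-dicarboxylate (all-trans; aryl cis to the C2 methyl) | COc1cc([C@@H]2[C@@H](C(=O)OC(C)(C)C)[C@H](CC/C(C)=C/C(=O)OC(C)(C)C)[C@@](N2)(C)C(=O)OC(C)(C)C)ccc1OC(=O)C(C)(C)C | intermediate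
13 | 1,1-diazene (N-nitrene) of pyrrolidine 12 | COc1cc([C@@H]2[C@@H](C(=O)OC(C)(C)C)[C@H](CC/C(C)=C/C(=O)OC(C)(C)C)[C@@]([N+]2=[N-])(C)C(=O)OC(C)(C)C)ccc1OC(=O)C(C)(C)C | intermediate
14 | 1,4-biradical from 13 after loss of N2 | COc1cc([CH][C@@H](C(=O)OC(C)(C)C)[C@H](CC/C(C)=C/C(=O)OC(C)(C)C)[C](C)C(=O)OC(C)(C)C)ccc1OC(=O)C(C)(C)C | intermediate
15 | di-tert-butyl (1R,2S,3S,4S)-2-[(3E)-5-tert-butoxy-3-methyl-5-oxopent-3-en-1-yl]-4-[3-methoxy-4-(pivaloyloxy)phenyl]-1-methylcyclobutane-1,3-dicarboxylate | COc1cc([C@@H]2[C@@H](C(=O)OC(C)(C)C)[C@H](CC/C(C)=C/C(=O)OC(C)(C)C)[C@@]2(C)C(=O)OC(C)(C)C)ccc1OC(=O)C(C)(C)C | intermediate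
16 | (1R,2S,3S,4S)-2-[(3E)-4-carboxy-3-methylbut-3-en-1-yl]-4-[3-methoxy-4-(pivaloyloxy)phenyl]-1-methylcyclobutane-1,3-dicarboxylic acid | COc1cc([C@@H]2[C@@H](C(=O)O)[C@H](CC/C(C)=C/C(=O)O)[C@@]2(C)C(=O)O)ccc1OC(=O)C(C)(C)C | intermediate
17 | but-2-yn-1-amine hydrochloride | CC#CCN.Cl | starting material
18 | tert-butyl but-2-yn-1-ylcarbamate | CC#CCNC(=O)OC(C)(C)C | intermediate
19 | (E)-1,4-dibromobut-2-ene | BrC/C=C/CBr | starting material
20 | tert-butyl [(2E)-4-bromobut-2-en-1-yl](but-2-yn-1-yl)carbamate | CC#CCN(C/C=C/CBr)C(=O)OC(C)(C)C | intermediate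
21 | tert-butyl (but-2-yn-1-yl)[(2R)-2-methylbut-3-en-1-yl]carbamate | CC#CCN(C[C@H](C)C=C)C(=O)OC(C)(C)C | intermediate
22 | hexacarbonyldicobalt complex of the alkyne of 21 | C[C]12[Co]3(=C=O)(=C=O)(=C=O)[Co]1(=C=O)(=C=O)(=C=O)[C]23CN(C[C@H](C)C=C)C(=O)OC(C)(C)C | intermediate
23 | tert-butyl (4R,4aR)-4,7-dimethyl-6-oxo-1,3,4,4a,5,6-hexahydro-2H-cyclopenta[c]pyridine-2-carboxylate | O=C1C[C@H]2C(CN(C(=O)OC(C)(C)C)C[C@@H]2C)=C1C | intermediate
24 | tert-butyl (4R,4aR,7S,7aS)-4,7-dimethyl-6-oxooctahydro-2H-cyclopenta[c]pyridine-2-carboxylate (7-methyl cis to C1) | O=C1C[C@H]2[C@H](CN(C(=O)OC(C)(C)C)C[C@@H]2C)[C@@H]1C | intermediate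
25 | tert-butyl (4R,4aR,7R,7aS)-4,7-dimethyl-6-oxooctahydro-2H-cyclopenta[c]pyridine-2-carboxylate (cis-fused; 7-methyl trans to C1) | O=C1C[C@H]2[C@H](CN(C(=O)OC(C)(C)C)C[C@@H]2C)[C@H]1C | intermediate
26 | tert-butyl (4R,4aR,6S,7R,7aS)-6-hydroxy-4,7-dimethyloctahydro-2H-cyclopenta[c]pyridine-2-carboxylate | O[C@H]1C[C@H]2[C@H](CN(C(=O)OC(C)(C)C)C[C@@H]2C)[C@H]1C | intermediate
27 | (4R,4aR,6S,7R,7aS)-2,4,7-trimethyloctahydro-1H-cyclopenta[c]pyridin-6-ol (6-epi amino alcohol; OH cis to the 7-methyl) | O[C@H]1C[C@H]2[C@H](CN(C)C[C@@H]2C)[C@H]1C | intermediate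
28 | O-pivaloyl derivative of the target | COc1cc([C@@H]2[C@@H](C(=O)O[C@@H]3C[C@H]4[C@H](CN(C)C[C@@H]4C)[C@H]3C)[C@H](CC/C(C)=C/C(=O)O[C@@H]3C[C@H]4[C@H](CN(C)C[C@@H]4C)[C@H]3C)[C@@]2(C)C(=O)O[C@@H]2C[C@H]3[C@H](CN(C)C[C@@H]3C)[C@H]2C)ccc1OC(=O)C(C)(C)C | intermediate
29 | CNP0251577.2 | COc1cc([C@@H]2[C@@H](C(=O)O[C@@H]3C[C@H]4[C@H](CN(C)C[C@@H]4C)[C@H]3C)[C@H](CC/C(C)=C/C(=O)O[C@@H]3C[C@H]4[C@H](CN(C)C[C@@H]4C)[C@H]3C)[C@@]2(C)C(=O)O[C@@H]2C[C@H]3[C@H](CN(C)C[C@@H]3C)[C@H]2C)ccc1O | target

**Step count and risks**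

Total steps: 17. Longest linear sequence: 9 steps (steps 9–15, then 16 and 17).

Step 6 (C5 epimerisation). The hindered, ester-flanked amine may not be dehydrogenated by the iridium catalyst, or the metal hydride may be passed on to the enoate instead of back to the imine. The fallback sets out from 11 and comes back at 12 by reversible hydrogen-atom transfer at the benzylic C5–H under light: [Ir{dF(CF3)ppy}2(dtbpy)]PF6 (1 mol%), 2,4,6-triisopropylbenzenethiol, MeOH, blue LED, rt. The thiyl radical abstracts the benzylic α-amino hydrogen and the thiol returns it, which should also lead to the more stable all-trans isomer; the run is stopped at equilibrium to limit thiyl-induced E/Z drift of the enoate. This fallback makes no compound outside the list (none, F0).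

Step 7 (ring contraction). The biradical may fragment by β-scission into two alkenes instead of closing, the crowded nitrogen may be aminated too slowly, or the arene may be oxidised at 80 °C. The fallback sets out from 12 and builds the same diazene stepwise at low temperature. Nitrosation (t-BuONO, CH2Cl2) gives the N-nitrosopyrrolidine F1. Reduction (Zn, AcOH, 0 °C) gives the N-aminopyrrolidine F2. Oxidation of this 1,1-disubstituted hydrazine (PhI(OAc)2, CH2Cl2, 0 °C to rt) gives 13, which loses N2 through 14 and comes back to the route at 15.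

Step 16 (threefold Mitsunobu). Esterification may stop short at the α-quaternary carboxyl, and the activated secondary alcohol may eliminate. The fallback forms the esters by acyl transfer with retention. From 27, Mitsunobu inversion with 4-nitrobenzoic acid (PPh3, DIAD, THF) gives the 6R 4-nitrobenzoate F3, and methanolysis (K2CO3, MeOH) gives the 6R amino alcohol F4. From 16, (COCl)2 with catalytic DMF in CH2Cl2 gives the tris(acyl chloride) F5. Acylation of three equivalents of F4 with F5 (Et3N, DMAP, CH2Cl2, 40 °C) comes back to the route at 28.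

**Further compounds**

F0 | step 6 | none | none
F1 | step 7 | di-tert-butyl (2S,3S,4S,5S)-5-[3-methoxy-4-(pivaloyloxy)phenyl]-2-methyl-1-nitroso-3-[(3E)-5-tert-butoxy-3-methyl-5-oxopent-3-en-1-yl]pyrrolidine-2,4-dicarboxylate | COc1cc([C@@H]2[C@@H](C(=O)OC(C)(C)C)[C@H](CC/C(C)=C/C(=O)OC(C)(C)C)[C@@](N2N=O)(C)C(=O)OC(C)(C)C)ccc1OC(=O)C(C)(C)C
F2 | step 7 | di-tert-butyl (2S,3S,4S,5S)-1-amino-5-[3-methoxy-4-(pivaloyloxy)phenyl]-2-methyl-3-[(3E)-5-tert-butoxy-3-methyl-5-oxopent-3-en-1-yl]pyrrolidine-2,4-dicarboxylate | COc1cc([C@@H]2[C@@H](C(=O)OC(C)(C)C)[C@H](CC/C(C)=C/C(=O)OC(C)(C)C)[C@@](N2N)(C)C(=O)OC(C)(C)C)ccc1OC(=O)C(C)(C)C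
F3 | step 16 | (4R,4aR,6R,7R,7aS)-2,4,7-trimethyloctahydro-1H-cyclopenta[c]pyridin-6-yl 4-nitrobenzoate | O=C(O[C@@H]1C[C@H]2[C@H](CN(C)C[C@@H]2C)[C@H]1C)c1ccc([N+](=O)[O-])cc1
F4 | step 16 | (4R,4aR,6R,7R,7aS)-2,4,7-trimethyloctahydro-1H-cyclopenta[c]pyridin-6-ol | O[C@@H]1C[C@H]2[C@H](CN(C)C[C@@H]2C)[C@H]1C
F5 | step 16 | tris(acyl chloride) of triacid 16 | COc1cc([C@@H]2[C@@H](C(=O)Cl)[C@H](CC/C(C)=C/C(=O)Cl)[C@@]2(C)C(=O)Cl)ccc1OC(=O)C(C)(C)C
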